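**Plan**

The target is a single 29-membered lactone ring (C1–C28 plus the ring oxygen) whose only functional group is the C1 ester. C2 is therefore the one ring carbon that can carry a stabilised carbanion, and the ring is cut at C2–C3, formed as a C2=C3 enoate by intramolecular Horner–Wadsworth–Emmons olefination.
The chain is cut further at the alkyl O–C28 ester bond (carboxylate alkylation) and at C14–C15 and C16–C17, on either side of a temporary C15≡C16 alkyne (two acetylide alkylations).
Forward: 12-bromododecan-1-ol (C3–C14) is joined to acetylene (C15, C16) and then to 1,12-dibromododecane (C17–C28). The remaining bromide is displaced by diethylphosphonoacetate (C1, C2), the hydroxyl end is oxidised to the aldehyde, the one ring closes at C2=C3, and a single hydrogenation removes the alkene and the alkyne.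
Stereochemistry: the target has no stereocentre and no double bond, so the alkene geometry from the ring closure is erased by the hydrogenation.

Key step: step 7

Remark: lithium acetylide–ethylenediamine complex is taken as the commercial form of acetylene, and the tetrahydropyranyl (THP) ethers are racemic at the acetal carbon, which has no consequence because the group is removed in step 4.

**Route**

Step 1
Reactants: 1 12-bromododecan-1-ol
Product: 2 2-[(12-bromododecyl)oxy]oxane
Conditions: 3,4-dihydro-2H-pyran (1.5 equiv), PPTS (cat.), CH2Cl2, rt
Reagents that add atoms: 3,4-dihydro-2H-pyran, C1=COCCC1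
Why: Acid-catalysed addition of the alcohol to the enol ether (tetrahydropyranylation) masks the hydroxyl as a base-stable acetal for the acetylide steps; the new acetal carbon forms as a racemate and is not controlled.

Step 2
Reactants: 2 2-[(12-bromododecyl)oxy]oxane; 3 lithium acetylide–ethylenediamine complex
Product: 4 2-(tetradec-13-yn-1-yloxy)oxane
Conditions: LiC≡CH·H2NCH2CH2NH2 (2 equiv), DMSO, 0 °C to rt
Reagents that add atoms: none
Why: SN2 alkylation of lithium acetylide by the primary bromide in DMSO (acetylide alkylation) forms C14–C15, the excess of acetylide keeping dialkylation low and the acetal being inert to the base.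

Step 3
Reactants: 4 2-(tetradec-13-yn-1-yloxy)oxane; 5 1,12-dibromododecane
Product: 7 2-[(26-bromohexacos-13-yn-1-yl)oxy]oxane, via lithium acetylide 6 (not isolated)
Conditions: n-BuLi (1.05 equiv), THF, −78 to 0 °C; then transferred slowly into 5 (4 equiv), THF/DMPU, 0 °C to rt
Reagents that add atoms: none
Why: Deprotonation of the terminal alkyne and SN2 alkylation of the lithium acetylide (acetylide alkylation) forms C16–C17, and inverse addition into an excess of the inexpensive dibromide should keep reaction at only one end dominant, the surplus 5 being removed by chromatography.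

Step 4
Reactants: 7 2-[(26-bromohexacos-13-yn-1-yl)oxy]oxane
Product: 8 26-bromohexacos-13-yn-1-ol
Conditions: PPTS (cat.), EtOH/THF, 55 °C
Reagents that add atoms: none
Why: Acid-catalysed transacetalisation to ethanol (THP ether cleavage) frees the alcohol while the primary bromide and the alkyne are untouched by the mild pyridinium acid.

Step 5
Reactants: 8 26-bromohexacos-13-yn-1-ol; 9 diethylphosphonoacetic acid
Product: 11 26-hydroxyhexacos-13-yn-1-yl 2-(diethoxyphosphoryl)acetate, via cesium 2-(diethoxyphosphoryl)acetate 10 (not isolated)
Conditions: 9 (1.5 equiv), Cs2CO3 (0.75 equiv), DMF, rt; then 8, 50 °C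
Reagents that add atoms: none
Why: Cesium carboxylate SN2 esterification of the primary bromide forms the O–C28 bond, and because the acid is in excess over Cs2CO3 no free carbonate remains, so neither the distal hydroxyl nor the acidic P–CH2–C(=O) position should be deprotonated and alkylated.

Step 6
Reactants: 11 26-hydroxyhexacos-13-yn-1-yl 2-(diethoxyphosphoryl)acetate
Product: 12 26-oxohexacos-13-yn-1-yl 2-(diethoxyphosphoryl)acetate
Conditions: Dess–Martin periodinane (1.3 equiv), CH2Cl2, 0 °C to rt; used directly in step 7
Reagents that add atoms: none
Why: Dess–Martin oxidation takes the primary alcohol to the aldehyde without base, so the phosphonoacetate is not deprotonated and no premature olefination should occur.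

Step 7
Reactants: 12 26-oxohexacos-13-yn-1-yl 2-(diethoxyphosphoryl)acetate
Product: 13 (E)-octacos-2-en-15-yn-28-olide
Conditions: LiCl (20 equiv), DBU (10 equiv), MeCN, rt; 12 in MeCN/THF added by syringe pump over about 12 h, final concentration about 1 mM
Reagents that add atoms: none
Why: LiCl chelates the phosphoryl and ester oxygens of 12, which acidifies the P–CH2–C(=O) position enough for DBU to generate a small stationary concentration of the lithium phosphonoenolate; this carbanion adds to the terminal aldehyde carbon (C3 of the lactone) and the β-alkoxyphosphonate collapses through an oxaphosphetane with irreversible loss of lithium diethyl phosphate to give the C2=C3 enoate. The closest known reaction type is the intramolecular Horner–Wadsworth–Emmons macrocyclisation under Masamune–Roush conditions, long used for large unsaturated macrolides. The 29-membered ring (28 carbons and the ester oxygen) closes in a 29-exo-trig addition of C2 to the aldehyde carbon, the carbonyl oxygen staying outside the ring until it leaves with phosphorus. No stereocentre is created, and the E geometry expected from a stabilised phosphonate in a strain-free large ring is of no consequence because the alkene is hydrogenated in step 8. The selectivity that matters is ring closure against intermolecular olefination, and it should be secured by slow addition into dilute base so that unreacted 12 never accumulates, by the irreversible elimination, and by the linear C15≡C16 unit that removes rotors from the chain. The amine base is too weak to enolise the aldehyde appreciably, so aldol self-condensation should not compete.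

Step 8
Reactants: 13 (E)-octacos-2-en-15-yn-28-olide
Product: 14 octacosanolide
Conditions: H2 (1 atm), Pd/C (10 wt% palladium on carbon), EtOAc, rt
Reagents that add atoms: none
Why: Heterogeneous catalytic hydrogenation saturates both the conjugated C2=C3 alkene and the C15≡C16 alkyne, while the ester C–O bonds are neither allylic nor benzylic and should not be hydrogenolysed.

**Compound list**

1 | 12-bromododecan-1-ol | OCCCCCCCCCCCCBr | starting material
2 | 2-[(12-bromododecyl)oxy]oxane (racemic THP ether) | BrCCCCCCCCCCCCOC1CCCCO1 | intermediate
3 | lithium acetylide–ethylenediamine complex | [Li]C#C.NCCN | starting material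
4 | 2-(tetradec-13-yn-1-yloxy)oxane (racemic) | C#CCCCCCCCCCCCCOC1CCCCO1 | intermediate
5 | 1,12-dibromododecane | BrCCCCCCCCCCCCBr | starting material
6 | [14-(oxan-2-yloxy)tetradec-1-yn-1-yl]lithium | [Li]C#CCCCCCCCCCCCCOC1CCCCO1 | intermediate
7 | 2-[(26-bromohexacos-13-yn-1-yl)oxy]oxane (racemic) | BrCCCCCCCCCCCCC#CCCCCCCCCCCCCOC1CCCCO1 | intermediate
8 | 26-bromohexacos-13-yn-1-ol | OCCCCCCCCCCCCC#CCCCCCCCCCCCCBr | intermediate
9 | diethylphosphonoacetic acid (2-(diethoxyphosphoryl)acetic acid) | CCOP(=O)(OCC)CC(=O)O | starting material
10 | cesium 2-(diethoxyphosphoryl)acetate | [Cs+].[O-]C(=O)CP(=O)(OCC)OCC | intermediate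
11 | 26-hydroxyhexacos-13-yn-1-yl 2-(diethoxyphosphoryl)acetate | CCOP(=O)(OCC)CC(=O)OCCCCCCCCCCCCC#CCCCCCCCCCCCCO | intermediate
12 | 26-oxohexacos-13-yn-1-yl 2-(diethoxyphosphoryl)acetate | CCOP(=O)(OCC)CC(=O)OCCCCCCCCCCCCC#CCCCCCCCCCCCC=O | intermediate
13 | (E)-octacos-2-en-15-yn-28-olide | O=C1/C=C/CCCCCCCCCCCC#CCCCCCCCCCCCCO1 | intermediate
14 | octacosanolide | O=C1CCCCCCCCCCCCCCCCCCCCCCCCCCCO1 | target

**Step count and risks**

Total step count: 8. Longest linear sequence: 8 steps, from 1 to 14.

Steps most likely to fail:

1. Step 7. Intermolecular olefination may outrun ring closure, so that cyclic dimers and linear oligomers form in place of the monomeric ring. Fallback: the ring is closed at the O–C28 bond instead, and C2=C3 is made intermolecularly. The fallback sets out from bromo alcohol 8. Dess–Martin oxidation would give 26-bromohexacos-13-ynal F1. Wittig olefination with tert-butyl (triphenylphosphoranylidene)acetate in CH2Cl2 would give tert-butyl (E)-28-bromooctacos-2-en-15-ynoate F2. Trifluoroacetic acid in CH2Cl2 would release (E)-28-bromooctacos-2-en-15-ynoic acid F3. Slow addition of F3 to Cs2CO3 in DMF at 60 °C under high dilution (cesium carboxylate macrolactonisation by intramolecular SN2) would then close the ring to lactone 13, where the route is rejoined before the hydrogenation.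

2. Step 3. The lithium acetylide may attack both ends of the dibromide or eliminate HBr from it, so that little of the singly alkylated bromide is obtained. Fallback: the differentiated chain ends are given up and the symmetric chain is built. The fallback sets out from alkyne 4, which is deprotonated as before and alkylated with a second portion of THP bromide 2 in THF/DMPU to give 1,26-bis(oxan-2-yloxy)hexacos-13-yne F4. PPTS in EtOH/THF would remove both acetals to give hexacos-13-yne-1,26-diol F5. Steglich monoesterification of F5, used in excess, with acid 9 (EDC·HCl, DMAP, CH2Cl2/THF) would give hydroxy ester 11, the unreacted diol being recovered; the route is rejoined at 11.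

3. Step 5. Displacement of the bromide by the carboxylate may be slow, and the acidic methylene of the ester already formed may then be alkylated at carbon by remaining bromide. Fallback: the ester is made by acylating an alcohol instead of alkylating a carboxylate. The fallback sets out from THP bromide 7. CsOAc in DMF would give 26-(oxan-2-yloxy)hexacos-13-yn-1-yl acetate F6. K2CO3 in MeOH/THF would give 26-(oxan-2-yloxy)hexacos-13-yn-1-ol F7. Steglich esterification with acid 9 (EDC·HCl, DMAP, CH2Cl2) would give 26-(oxan-2-yloxy)hexacos-13-yn-1-yl 2-(diethoxyphosphoryl)acetate F8. PPTS in EtOH would then remove the acetal to give hydroxy ester 11, where the route is rejoined.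

**Further compounds**

F1 | step 7 | 26-bromohexacos-13-ynal | O=CCCCCCCCCCCCC#CCCCCCCCCCCCCBr
F2 | step 7 | tert-butyl (E)-28-bromooctacos-2-en-15-ynoate | CC(C)(C)OC(=O)/C=C/CCCCCCCCCCCC#CCCCCCCCCCCCCBr
F3 | step 7 | (E)-28-bromooctacos-2-en-15-ynoic acid | OC(=O)/C=C/CCCCCCCCCCCC#CCCCCCCCCCCCCBr
F4 | step 3 | 1,26-bis(oxan-2-yloxy)hexacos-13-yne | O1CCCCC1OCCCCCCCCCCCCC#CCCCCCCCCCCCCOC1CCCCO1
F5 | step 3 | hexacos-13-yne-1,26-diol | OCCCCCCCCCCCCC#CCCCCCCCCCCCCO
F6 | step 5 | 26-(oxan-2-yloxy)hexacos-13-yn-1-yl acetate | CC(=O)OCCCCCCCCCCCCC#CCCCCCCCCCCCCOC1CCCCO1
F7 | step 5 | 26-(oxan-2-yloxy)hexacos-13-yn-1-ol | OCCCCCCCCCCCCC#CCCCCCCCCCCCCOC1CCCCO1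
F8 | step 5 | 26-(oxan-2-yloxy)hexacos-13-yn-1-yl 2-(diethoxyphosphoryl)acetate | CCOP(=O)(OCC)CC(=O)OCCCCCCCCCCCCC#CCCCCCCCCCCCCOC1CCCCO1
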